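**Retrosynthetic overview**

1. Target ⇒ acylation of the C9 alcohol ⇒ 9-hydroxy-7-tiglate ⇒ key C–O step: Evans–Tishchenko redox esterification of the 7-hydroxy-1,9-dione with tiglic aldehyde (forms the O7–acyl bond, sets C9, tells the two oxygens apart).
2. 7-Hydroxy-1,9-dione ⇒ C7–O bond by ligand-controlled conjugate borylation/oxidation of the tricyclic dienedione ⇒ allylic oxidation and dehydration of a tricyclic ketol.
3. Ketol ⇒ cyclobutane (C4–C10) by enolate/epoxide 4-exo closure in a cis-fused cyclohexene oxide–cycloheptenone.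
4. Cycloheptenone ⇒ ring-closing metathesis; cyclohexene ⇒ asymmetric Diels–Alder reaction of a triene (from prenal and prenylmagnesium chloride) with methyl vinyl ketone.
5. Ring order: cyclohexene, then cycloheptenone, then cyclobutane; ketone at C1 and both esters last.

Assumption: tricyclic compounds carry longipinane numbers (C1 = cyclohexenone carbonyl, C2=C3 with the methyl on C3, C4 and C11 = cyclobutane CH bonded to C3 and C1, C5 = cyclobutane CH bonded to C6, C6 = CMe2, C7–C9 = rest of the seven-membered ring, C10 = quaternary methyl-bearing cyclobutane carbon).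
Assumption: the facial sense of the two catalyst-controlled steps (3 and 11) is as written; if an assay shows the opposite sense, the mirror-image catalyst or ligand is used.

**Step 1**
Reactants: 1 3-methylbut-2-enal; 2 (3-methylbut-2-en-1-yl)magnesium chloride
Product: 3 3,3,6-trimethylhepta-1,5-dien-4-ol (racemic)
Conditions: THF, −78 → 0 °C; then H2O
Reagents that add atoms: none
Why: Carbonyl allylation with an allylic Grignard reagent, which bonds through its γ-carbon (six-membered transition state) and adds 1,2 to give the 1,1-dimethylallyl carbinol; the carbinol centre is racemic and is removed in step 2.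

**Step 2**
Reactants: 3 3,3,6-trimethylhepta-1,5-dien-4-ol
Product: 4 (3E)-2,5,5-trimethylhepta-1,3,6-triene
Conditions: TsOH·H2O (1 mol%), toluene, 90 °C, Dean–Stark
Reagents that add atoms: none
Why: Acid-catalysed 1,4-dehydration (E1) through the allyl cation; only the methyl groups carry a β-hydrogen (the other neighbour is quaternary), so one conjugated diene forms, with the bulky group trans.

**Step 3**
Reactants: 4 (3E)-2,5,5-trimethylhepta-1,3,6-triene; 5 but-3-en-2-one
Product: 6 1-[(1R,2S)-4-methyl-2-(2-methylbut-3-en-2-yl)cyclohex-3-en-1-yl]ethan-1-one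
Conditions: (S)-o-tolyl-CBS-oxazaborolidine (20 mol%), Tf2NH (16 mol%), CH2Cl2, −78 → −40 °C
Reagents that add atoms: none
Why: Lewis-acid-catalysed Diels–Alder reaction in which the 1-alkyl and 2-methyl groups of the diene both direct the acetyl-bearing carbon next to the substituted terminus (ortho/para rule), the endo transition state puts acetyl cis to the tert-alkyl group, and the chiral oxazaborolidinium cation blocks one face of the bound enone, which sets both ring stereocentres.

**Step 4**
Reactants: 6 1-[(1R,2S)-4-methyl-2-(2-methylbut-3-en-2-yl)cyclohex-3-en-1-yl]ethan-1-one; 7 p-toluenesulfonylmethyl isocyanide (TosMIC)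
Product: 8 2-[(1R,2R)-4-methyl-2-(2-methylbut-3-en-2-yl)cyclohex-3-en-1-yl]propanenitrile (both epimers at the nitrile α-carbon; ring centres unchanged, descriptor change is formal)
Conditions: t-BuOK, DME, EtOH (2 equiv), 0 → 25 °C
Reagents that add atoms: none
Why: Van Leusen reductive cyanation, in which the TosMIC anion adds to the ketone and the oxazoline intermediate is opened and deformylated to the one-carbon-longer nitrile; addition outruns enolisation at 0 °C so the ring centres stay cis, and the uncontrolled α-nitrile centre becomes an enolate carbon in step 8.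

**Step 5**
Reactants: 8 2-[(1R,2R)-4-methyl-2-(2-methylbut-3-en-2-yl)cyclohex-3-en-1-yl]propanenitrile; 9 vinylmagnesium bromide
Product: 11 4-[(1R,2R)-4-methyl-2-(2-methylbut-3-en-2-yl)cyclohex-3-en-1-yl]pent-1-en-3-one (C4 epimers), via N-bromomagnesio ketimine 10 (not isolated)
Conditions: CuBr·SMe2 (5 mol%), THF, 0 → 50 °C; then 1 M HCl, 0 °C
Reagents that add atoms: water, O
Why: Grignard addition to a nitrile stops at the metallo-imine, so hydrolysis gives the vinyl ketone without over-addition; CuBr catalysis favours addition over α-deprotonation, and no stereocentre is set.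

**Step 6**
Reactants: 11 4-[(1R,2R)-4-methyl-2-(2-methylbut-3-en-2-yl)cyclohex-3-en-1-yl]pent-1-en-3-one
Product: 12 (1R,7R)-2,6,6,9-tetramethylbicyclo[5.4.0]undeca-4,8-dien-3-one (cis-fused, C2 epimers)
Conditions: second-generation Grubbs catalyst (5 mol%), CH2Cl2 (5 mM), 40 °C
Reagents that add atoms: none
Why: Ring-closing metathesis of the vinyl ketone with the neopentyl vinyl group, which sit cis on adjacent ring carbons, closes the cycloheptenone with loss of ethene; the trisubstituted ring alkene does not take part.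

**Step 7**
Reactants: 12 (1R,7R)-2,6,6,9-tetramethylbicyclo[5.4.0]undeca-4,8-dien-3-one
Product: 13 8,9-epoxy-2,6,6,9-tetramethylbicyclo[5.4.0]undec-4-en-3-one (cis-fused, oxygen on the face opposite the seven-membered ring, C2 epimers)
Conditions: mCPBA, CH2Cl2, 0 °C
Reagents that add atoms: 3-chloroperbenzoic acid, OOC(=O)c1cccc(Cl)c1
Why: Prilezhaev epoxidation in which the electron-rich trisubstituted alkene reacts and the enone does not; the peracid comes from the face opposite the cis-fused seven-membered ring (the adjacent CMe2 blocks the other face), which places the oxygen anti to C10.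

**Step 8**
Reactants: 13 8,9-epoxy-2,6,6,9-tetramethylbicyclo[5.4.0]undec-4-en-3-one
Product: 15 (3R,4S,5R,10S,11R)-3-hydroxylongipin-7-en-9-one, via potassium dienolate 14 (not isolated)
Conditions: KN(SiMe3)2 (1.2 equiv), THF, −78 → 45 °C; then H2O
Reagents that add atoms: none
Why: Intramolecular enolate alkylation by epoxide opening (Stork-type 4-exo-tet closure): C10 is the only enolisable position of the cross-conjugated enone, it attacks the secondary epoxide carbon C4 from the back with inversion to close the cyclobutane, and the ring tether forces the configuration of quaternary C10 while C3 keeps its oxygen.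

**Step 9**
Reactants: 15 (3R,4S,5R,10S,11R)-3-hydroxylongipin-7-en-9-one
Product: 16 (4R,5R,10S,11R)-longipina-2,7-dien-9-one
Conditions: SOCl2, pyridine, CH2Cl2, −30 → 0 °C
Reagents that add atoms: none
Why: E2 dehydration of the tertiary alcohol through its chlorosulfite: an anti-periplanar C2–H is present, the bridgehead C4–H cannot be lost (Bredt), the endocyclic trisubstituted alkene is favoured over the exocyclic one, and the basic medium suppresses cationic rearrangement of the cyclobutane.

**Step 10**
Reactants: 16 (4R,5R,10S,11R)-longipina-2,7-dien-9-one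
Product: 17 (4R,5S,10R,11R)-longipina-2,7-diene-1,9-dione
Conditions: CrO3, 3,5-dimethylpyrazole, CH2Cl2, −20 °C
Reagents that add atoms: chromium trioxide, O=[Cr](=O)=O
Why: Allylic oxidation of the ring CH2 next to the trisubstituted alkene (the selectivity of α-pinene to verbenone); the other alkene is an enone without allylic hydrogens and no stereocentre changes.

**Step 11**
Reactants: 17 (4R,5S,10R,11R)-longipina-2,7-diene-1,9-dione
Product: 19 (4R,5S,7R,10R,11R)-7-hydroxylongipin-2-ene-1,9-dione, via C7 pinacol boronate 18 (not isolated)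
Conditions: CuCl (5 mol%), (R)-DTBM-SEGPHOS (6 mol%), NaOt-Bu (10 mol%), B2pin2, MeOH (2 equiv), THF, 25 °C; then NaBO3·4H2O, THF/H2O, 0 °C
Reagents that add atoms: sodium perborate, [Na+].[O-]OB=O (the C7 oxygen); bis(pinacolato)diboron, CC1(C)OB(OC1(C)C)B1OC(C)(C)C(C)(C)O1 (boron of 18 only)
Why: Copper-catalysed asymmetric conjugate borylation followed by oxidation with retention: the β-monosubstituted cycloheptenone reacts faster than the β,β-disubstituted bridged enone, the two faces at C7 differ only at remote C1/C3 so the chiral bisphosphine sets C7 as R, and perborate turns C–B into the C7–O bond.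

**Step 12**
Reactants: 19 (4R,5S,7R,10R,11R)-7-hydroxylongipin-2-ene-1,9-dione; 20 (2E)-2-methylbut-2-enal
Product: 22 (4R,5S,7R,9R,10R,11R)-9-hydroxy-1-oxolongipin-2-en-7-yl (2E)-2-methylbut-2-enoate, via C7 hemiacetal 21 (not isolated)
Conditions: SmI2 (30 mol%) premixed with 20 (6 equiv), THF, −10 °C, dark
Reagents that add atoms: none
Why: Proposed new method: an Evans–Tishchenko redox esterification with an α,β-unsaturated, α-branched aldehyde as hydride donor on a cyclic β-hydroxy ketone flanked by two quaternary carbons. The trivalent samarium alkoxide formed from SmI2 and 20 binds the oxygen of the C7 hemiacetal and the C9 carbonyl. The hemiacetal C–H is then passed as hydride to C9 across the ring on the face of the C7–O bond (six-membered chair-like transition state). This gives the free C9 alcohol trans to O7 (9R) and turns the hemiacetal into the tiglate on O7, and the C=C of 20 stays intact because only the formyl hydrogen moves and the ester gains conjugation. The closest known reaction is the samarium-catalysed Evans–Tishchenko reduction of acyclic β-hydroxy ketones with saturated or aromatic aldehydes (a Meerwein–Ponndorf–Verley-type hydride shift).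

**Step 13**
Reactants: 22 (4R,5S,7R,9R,10R,11R)-9-hydroxy-1-oxolongipin-2-en-7-yl (2E)-2-methylbut-2-enoate; 23 3-methylbut-2-enoyl chloride
Product: 24 (4R,5S,7R,9R,10R,11R)-7-[(2E)-2-methylbut-2-enoyloxy]-1-oxolongipin-2-en-9-yl 3-methylbut-2-enoate (CNP0257816.1)
Conditions: pyridine, DMAP (0.2 equiv), CH2Cl2, 0 → 25 °C
Reagents that add atoms: none
Why: DMAP-catalysed esterification of the remaining hindered secondary alcohol; no stereocentre is touched, weakly basic pyridine avoids deconjugation of the acid chloride through the vinylketene, and the trans-1,3 arrangement prevents acyl migration.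

**Compound list**

1 | 3-methylbut-2-enal | CC(C)=CC=O | starting material
2 | (3-methylbut-2-en-1-yl)magnesium chloride | CC(C)=CC[Mg]Cl | starting material
3 | 3,3,6-trimethylhepta-1,5-dien-4-ol (racemic) | CC(C)=CC(O)C(C)(C)C=C | intermediate
4 | (3E)-2,5,5-trimethylhepta-1,3,6-triene | C=CC(C)(C)/C=C/C(C)=C | intermediate
5 | but-3-en-2-one | CC(=O)C=C | starting material
6 | 1-[(1R,2S)-4-methyl-2-(2-methylbut-3-en-2-yl)cyclohex-3-en-1-yl]ethan-1-one | CC(=O)[C@@H]1CCC(C)=C[C@@H]1C(C)(C)C=C | intermediate
7 | p-toluenesulfonylmethyl isocyanide | Cc1ccc(cc1)S(=O)(=O)C[N+]#[C-] | starting material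
8 | 2-[(1R,2R)-4-methyl-2-(2-methylbut-3-en-2-yl)cyclohex-3-en-1-yl]propanenitrile (α-epimers) | CC(C#N)[C@@H]1CCC(C)=C[C@@H]1C(C)(C)C=C | intermediate
9 | vinylmagnesium bromide | C=C[Mg]Br | starting material
10 | N-bromomagnesio ketimine of 11 | C=CC(=N[Mg]Br)C(C)[C@@H]1CCC(C)=C[C@@H]1C(C)(C)C=C | intermediate
11 | 4-[(1R,2R)-4-methyl-2-(2-methylbut-3-en-2-yl)cyclohex-3-en-1-yl]pent-1-en-3-one (C4 epimers) | C=CC(=O)C(C)[C@@H]1CCC(C)=C[C@@H]1C(C)(C)C=C | intermediate
12 | (1R,7R)-2,6,6,9-tetramethylbicyclo[5.4.0]undeca-4,8-dien-3-one (C2 epimers) | C1=CC(=O)C(C)[C@@H]2CCC(C)=C[C@@H]2C1(C)C | intermediate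
13 | 8,9-epoxy-2,6,6,9-tetramethylbicyclo[5.4.0]undec-4-en-3-one (epoxide anti to the seven-membered ring) | C1=CC(=O)C(C)[C@@H]2CC[C@@]3(C)O[C@H]3[C@@H]2C1(C)C | intermediate
14 | potassium dienolate of 13 | C1=CC([O-])=C(C)[C@@H]2CC[C@@]3(C)O[C@H]3[C@@H]2C1(C)C.[K+] | intermediate
15 | (3R,4S,5R,10S,11R)-3-hydroxylongipin-7-en-9-one | C1=CC(=O)[C@@]2(C)[C@@H]3CC[C@@](C)(O)[C@H]2[C@@H]3C1(C)C | intermediate
16 | (4R,5R,10S,11R)-longipina-2,7-dien-9-one | C1=CC(=O)[C@@]2(C)[C@@H]3CC=C(C)[C@H]2[C@@H]3C1(C)C | intermediate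
17 | (4R,5S,10R,11R)-longipina-2,7-diene-1,9-dione | C1=CC(=O)[C@@]2(C)[C@@H]3C(=O)C=C(C)[C@H]2[C@@H]3C1(C)C | intermediate
18 | 7-(4,4,5,5-tetramethyl-1,3,2-dioxaborolan-2-yl)longipin-2-ene-1,9-dione (7R) | CC1(C)OB(OC1(C)C)[C@@H]2CC(=O)[C@@]3(C)[C@@H]4C(=O)C=C(C)[C@H]3[C@@H]4C2(C)C | intermediate
19 | (4R,5S,7R,10R,11R)-7-hydroxylongipin-2-ene-1,9-dione | O[C@@H]1CC(=O)[C@@]2(C)[C@@H]3C(=O)C=C(C)[C@H]2[C@@H]3C1(C)C | intermediate
20 | (2E)-2-methylbut-2-enal | C/C=C(\C)C=O | starting material
21 | C7 hemiacetal of 19 with 20 | C/C=C(\C)C(O)O[C@@H]1CC(=O)[C@@]2(C)[C@@H]3C(=O)C=C(C)[C@H]2[C@@H]3C1(C)C | intermediate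
22 | (4R,5S,7R,9R,10R,11R)-9-hydroxy-1-oxolongipin-2-en-7-yl (2E)-2-methylbut-2-enoate | C/C=C(\C)C(=O)O[C@@H]1C[C@@H](O)[C@@]2(C)[C@@H]3C(=O)C=C(C)[C@H]2[C@@H]3C1(C)C | intermediate
23 | 3-methylbut-2-enoyl chloride | CC(C)=CC(Cl)=O | starting material
24 | (4R,5S,7R,9R,10R,11R)-7-[(2E)-2-methylbut-2-enoyloxy]-1-oxolongipin-2-en-9-yl 3-methylbut-2-enoate | C/C=C(\C)C(=O)O[C@@H]1C[C@@H](OC(=O)C=C(C)C)[C@@]2(C)[C@@H]3C(=O)C=C(C)[C@H]2[C@@H]3C1(C)C | target

**Step count and risks**

Total steps: 13. Longest linear sequence: 13.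

Steps most likely to fail:

Step 3 (the hindered 1-tert-alkyl diene may react slowly or with low ee under the cationic boron catalyst). Fallback by auxiliary control; it sets out from 4 and comes back to the route at 6. Triene 4 and (4S)-3-acryloyl-4-benzyl-1,3-oxazolidin-2-one with Et2AlCl (CH2Cl2, −78 °C) give the endo imide adduct (4S)-4-benzyl-3-{[(1R,2S)-4-methyl-2-(2-methylbut-3-en-2-yl)cyclohex-3-en-1-yl]carbonyl}-1,3-oxazolidin-2-one F1. MeONHMe·HCl with AlMe3 exchanges the auxiliary for the Weinreb amide (1R,2S)-N-methoxy-N,4-dimethyl-2-(2-methylbut-3-en-2-yl)cyclohex-3-ene-1-carboxamide F2, and MeMgBr then gives 6.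

Step 8 (closing a four-membered ring with a ketone enolate may lose to O-alkylation or base-induced epoxide isomerisation). Fallback with a nitrile-stabilised carbanion and the cyclobutane made before the seven-membered ring; it sets out from 8 and comes back at 15. mCPBA converts 8 into the epoxy nitrile 2-[6-methyl-2-(2-methylbut-3-en-2-yl)-7-oxabicyclo[4.1.0]heptan-3-yl]propanenitrile F3. KN(SiMe3)2 closes the cyclobutane by the classical epoxy-nitrile cyclisation to 2-hydroxy-2,6-dimethyl-7-(2-methylbut-3-en-2-yl)bicyclo[3.1.1]heptane-6-carbonitrile F4. This fallback has its own weak point: the configuration at the nitrile-bearing carbon is not enforced by a ring, and only the epimer with the nitrile next to the tert-alkyl group can go on. Excess vinylmagnesium bromide (CuBr·SMe2), then acid, gives the vinyl ketone 1-[2-hydroxy-2,6-dimethyl-7-(2-methylbut-3-en-2-yl)bicyclo[3.1.1]heptan-6-yl]prop-2-en-1-one F5, and ring-closing metathesis with the second-generation Grubbs catalyst gives 15.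

Step 12 (the proposed new step: hemiacetal formation at the neopentyl C7 alcohol, or hydride transfer from an enal hemiacetal, may be too slow, and retro-aldol opening of 19 may compete). Fallback with known chemistry, hydroxyl-directed reduction and stepwise acylation; it sets out from 19 and comes back at 24. Me4NBH(OAc)3 (MeCN/AcOH, −30 °C; hydride delivered from the O7-bound borohydride, anti) gives the diol (4R,5S,7R,9R,10R,11R)-7,9-dihydroxylongipin-2-en-1-one F6. One equivalent of 23 (pyridine, −20 °C) should acylate the C9 hydroxyl first, since C7–OH sits next to the CMe2 carbon, to give (4R,5S,7R,9R,10R,11R)-7-hydroxy-1-oxolongipin-2-en-9-yl 3-methylbut-2-enoate F7; this site selectivity is an expectation, and the wrong mono-ester is recycled by methanolysis. Tiglic acid under Yamaguchi conditions (2,4,6-trichlorobenzoyl chloride, Et3N, DMAP) then esterifies C7–OH to give 24.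

**Further compounds**

F1 | step 3 | (4S)-4-benzyl-3-{[(1R,2S)-4-methyl-2-(2-methylbut-3-en-2-yl)cyclohex-3-en-1-yl]carbonyl}-1,3-oxazolidin-2-one | O=C1OC[C@H](Cc2ccccc2)N1C(=O)[C@@H]3CCC(C)=C[C@@H]3C(C)(C)C=C
F2 | step 3 | (1R,2S)-N-methoxy-N,4-dimethyl-2-(2-methylbut-3-en-2-yl)cyclohex-3-ene-1-carboxamide | CON(C)C(=O)[C@@H]1CCC(C)=C[C@@H]1C(C)(C)C=C
F3 | step 8 | 2-[6-methyl-2-(2-methylbut-3-en-2-yl)-7-oxabicyclo[4.1.0]heptan-3-yl]propanenitrile | CC(C#N)[C@@H]1CC[C@@]2(C)O[C@H]2[C@@H]1C(C)(C)C=C
F4 | step 8 | 2-hydroxy-2,6-dimethyl-7-(2-methylbut-3-en-2-yl)bicyclo[3.1.1]heptane-6-carbonitrile | N#C[C@@]1(C)[C@@H]2CC[C@@](C)(O)[C@H]1[C@@H]2C(C)(C)C=C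
F5 | step 8 | 1-[2-hydroxy-2,6-dimethyl-7-(2-methylbut-3-en-2-yl)bicyclo[3.1.1]heptan-6-yl]prop-2-en-1-one | C=CC(=O)[C@@]1(C)[C@@H]2CC[C@@](C)(O)[C@H]1[C@@H]2C(C)(C)C=C
F6 | step 12 | (4R,5S,7R,9R,10R,11R)-7,9-dihydroxylongipin-2-en-1-one | O[C@@H]1C[C@@H](O)[C@@]2(C)[C@@H]3C(=O)C=C(C)[C@H]2[C@@H]3C1(C)C
F7 | step 12 | (4R,5S,7R,9R,10R,11R)-7-hydroxy-1-oxolongipin-2-en-9-yl 3-methylbut-2-enoate | O[C@@H]1C[C@@H](OC(=O)C=C(C)C)[C@@]2(C)[C@@H]3C(=O)C=C(C)[C@H]2[C@@H]3C1(C)C
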